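**Retrosynthetic overview**

1. The succinimide is the last ring: C12–C13 comes from an Evans syn-aldol of a C12 aldehyde with an (R)-oxazolidinone 3-cyanopropanoyl imide; nitrile hydration and N-acyl transfer then close the imide.
2. C2–Cl comes from a C2 ketone (hydride from the α face gives the 2β-ol, Appel inversion gives 2α-Cl); the 7β-acetate comes from a C7 silyl ether through the 8(17)-en-7-one.
3. Key disconnection: rings A and B are made together from a monocyclic 2-alkyl-3,3-dimethylcyclobutanone. Rhodium cleaves C2–C5 and inserts the tethered isopropenyl group C10=C1, so the four-membered ring (C2, C3, C4, C5) grows by two atoms into ring A while the new C5–C10 bond closes ring B.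
4. Enabling feature: in ring A, C2 is flanked by two CH2 groups (C1, C3), each next to a quaternary carbon (C10, C4). With a C2 ketone, C2–C3–C4(Me2)–C5 is a 3,3-dimethylcyclobutanone unit and C1/C10/C20 is an isopropenyl group.
5. The cyclobutanone comes from 3,3-dimethylcyclobutanone (RAMP hydrazone, sets C5) and a vinyl oxirane whose C9 centre, isopropenyl group, C7, C8, C11 and C12 derive from (S)-carvone. Ring order: four-membered ring (purchased), then rings A and B in one step, then the succinimide.

Key step: step 10

Remark: atoms carry labdane numbers (C1–C10 decalin, C11/C12 side chain, C17 exocyclic methylene, C18/C19 gem-dimethyl, C20 angular methyl); β is the face of C20.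

Assumption: RAMP (step 8) is taken as the matched choice for the 5S centre, from the usual azaenolate model; if its sense proves opposite, the antipodal reagent is used. The enantiomer of DTBM-SEGPHOS in step 10 is chosen to match the 5S centre.

**Route**

Step 1
Reactants: 1 (S)-(+)-carvone
Product: 2 (1S,4S,6S)-1-methyl-4-(prop-1-en-2-yl)-7-oxabicyclo[4.1.0]heptan-2-one (trans-carvone oxide)
Conditions: 30% H2O2, NaOH (aq.), MeOH, 0 °C
Reagents that add atoms: hydrogen peroxide, OO
Why: Weitz–Scheffer nucleophilic epoxidation touches only the enone (the isopropenyl group is not electrophilic), and hydroperoxide adds anti to the isopropenyl group to give the trans epoxide, whose two new centres are excised in step 2.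

Step 2
Reactants: 2 trans-carvone oxide
Product: 3 (3S)-5-oxo-3-(prop-1-en-2-yl)pentanoic acid
Conditions: H5IO6 (2.5 equiv), THF/H2O, 0 °C to rt
Reagents that add atoms: water, O
Why: Acid-mediated hydrolysis of the epoxide to the 2,3-diol and periodate (Malaprade-type) cleavage of the glycol and α-ketol bonds excise carvone C2 with its methyl group as acetic acid, leaving C1 as the acid and C3 as the aldehyde, while the isopropenyl-bearing centre (future C9) is untouched.

Step 3
Reactants: 3 aldehyde acid
Product: 4 methyl (3S)-5,5-dimethoxy-3-(prop-1-en-2-yl)pentanoate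
Conditions: HC(OMe)3, MeOH, p-TsOH·H2O (5 mol %), rt to 40 °C
Reagents that add atoms: trimethyl orthoformate, COC(OC)OC; methanol, CO
Why: Acid-catalysed acetalization and orthoester-driven esterification differentiate the two arms in one operation (aldehyde arm becomes C11–C12 as dimethyl acetal, acid arm becomes C8–C7 as methyl ester) without touching the stereocentre.

Step 4
Reactants: 4 acetal ester
Product: 5 (3R)-5,5-dimethoxy-3-(prop-1-en-2-yl)pentanal
Conditions: i-Bu2AlH (1.1 equiv), CH2Cl2, −78 °C; sodium potassium tartrate work-up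
Reagents that add atoms: none
Why: Half-reduction of the methyl ester by i-Bu2AlH at −78 °C stops at the aldehyde through the stable aluminium hemiacetal, and the acetal is inert to hydride.

Step 5
Reactants: 5 acetal aldehyde
Product: 6 (3R)-5,5-dimethoxy-2-methylidene-3-(prop-1-en-2-yl)pentanal
Conditions: 37% aq. HCHO, pyrrolidine (10 mol %), propionic acid (10 mol %), i-PrOH, 45 °C
Reagents that add atoms: formaldehyde, C=O
Why: Amine-catalysed Mannich condensation with formaldehyde and elimination (organocatalytic α-methylenation of an aldehyde) places C17 on the only α-carbon (C8), and C9 is not epimerized because it is not part of the enamine.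

Step 6
Reactants: 6 enal
Product: 7 2-[(3R)-5,5-dimethoxy-3-(prop-1-en-2-yl)pent-1-en-2-yl]oxirane (both epimers at the oxirane CH, future C7)
Conditions: Me3S+ I−, KN(SiMe3)2, THF, −20 to 0 °C
Reagents that add atoms: trimethylsulfonium iodide, C[S+](C)C.[I-]
Why: Corey–Chaykovsky epoxidation: dimethylsulfonium methylide adds 1,2 to the enal and the betaine closes to the vinyl oxirane, bringing in C6; the new C7 centre is not controlled, and both epimers converge at ketone 19.

Step 7
Reactants: 8 3,3-dimethylcyclobutan-1-one; 9 RAMP, (R)-1-amino-2-(methoxymethyl)pyrrolidine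
Product: 10 (2R)-N-(3,3-dimethylcyclobutylidene)-2-(methoxymethyl)pyrrolidin-1-amine
Conditions: neat, 4 Å molecular sieves, 60 °C
Reagents that add atoms: none
Why: Hydrazone condensation of a strained, unhindered ketone with the RAMP auxiliary; the ketone is symmetric, so no regio- or geometric isomers arise.

Step 8
Reactants: 10 RAMP hydrazone; 7 vinyl oxirane
Product: 13 RAMP hydrazone of (2S)-2-[(4R)-2-(tert-butyldimethylsilyloxy)-6,6-dimethoxy-3-methylidene-4-(prop-1-en-2-yl)hexyl]-3,3-dimethylcyclobutan-1-one (both epimers at the silyloxy carbon), via lithium azaenolate 11 (not isolated), via lithium alkoxide 12 (not isolated)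
Conditions: LiN(i-Pr)2, THF, 0 °C; then 7, −78 °C to rt; then t-BuMe2SiCl, DMPU, 0 °C to rt
Reagents that add atoms: tert-butyldimethylsilyl chloride, CC(C)(C)[Si](C)(C)Cl
Why: Enders RAMP-hydrazone alkylation: the lithium azaenolate opens the oxirane by SN2 attack at the terminal carbon C6, the chelated methoxymethylpyrrolidine shields one face so that C5 is set as S, and the alkoxide is silylated in situ so that no hemiketal can form after hydrolysis.

Step 9
Reactants: 13 silyloxy RAMP hydrazone
Product: 14 (2S)-2-[(4R)-2-(tert-butyldimethylsilyloxy)-6,6-dimethoxy-3-methylidene-4-(prop-1-en-2-yl)hexyl]-3,3-dimethylcyclobutan-1-one (both epimers at C2' of the chain, future C7)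
Conditions: CuCl2 (aq.), THF, pH 7 phosphate buffer, rt
Reagents that add atoms: water, O
Why: Copper-assisted hydrazone hydrolysis at pH 7 frees the cyclobutanone without acid (acetal and silyl ether survive) and without enolization of the C5 stereocentre.

Step 10
Reactants: 14 cyclobutanone
Product: 15 (5S,9R,10S)-7-(tert-butyldimethylsilyloxy)-12,12-dimethoxy-13,14,15,16-tetranorlabd-8(17)-en-2-one (trans-decalin, both C7 epimers)
Conditions: [Rh(C2H4)2Cl]2 (5 mol %), DTBM-SEGPHOS (12 mol %, matched enantiomer), 1,4-dioxane, 40 °C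
Reagents that add atoms: none
Why: Monovalent rhodium, held by the tethered olefin, adds oxidatively into the strained C2–C5 acyl–alkyl bond of 14 to give a five-membered acyl(alkyl) complex of trivalent rhodium, the isopropenyl group C10=C1 inserts into the Rh–C5 bond, and C(acyl)–C(sp3) reductive elimination forms C1–C2, so the four-membered ring (C2, C3, C4, C5) becomes ring A by gaining C10 and C1. The closest known reaction type is the rhodium-catalysed intramolecular olefin carboacylation ("cut-and-sew") of cyclobutanones with an olefin tether on the α-carbon, which gives trans-fused bicyclic ketones, and of benzocyclobutenones with 1,1-disubstituted olefins, which gives quaternary centres. Ring B closes by 6-exo migratory insertion (new C5–C10 bond), and ring A closes by reductive elimination from the seven-membered rhodacycle (new C1–C2 bond), a two-atom ring expansion. C5 keeps the configuration set in step 8 because the alkyl group migrates with retention; C10 is set in the insertion, where a chair-like tether with the C9 side chain equatorial and C4 of the rhodacycle anti to C9 should give the trans fusion (10S, C20 on the β face), reinforced by the matched ligand. The step needs cleavage of C2–C5 and not C2–C3 (only that rhodacycle can reach the olefin, and the other oxidative addition is reversible), insertion of the isopropenyl group and not the C8=C17 methylene (which would have to form a four-membered ring or a tertiary alkylrhodium), and insertion faster than β-hydride loss from C6 (favoured by the chelated olefin and the low temperature).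

Step 11
Reactants: 15 decalin-2-one
Product: 16 (2R,5S,9R,10S)-7-(tert-butyldimethylsilyloxy)-12,12-dimethoxy-13,14,15,16-tetranorlabd-8(17)-en-2β-ol (both C7 epimers)
Conditions: LiBH(s-Bu)3, THF, −78 °C; then NaOH, H2O2, 0 °C
Reagents that add atoms: none
Why: Hydride reduction of a hindered cyclohexanone: the β face of C2 is blocked by the two syn-axial methyl groups on C4 and C10, so the bulky borohydride attacks from the α face and gives the axial 2β-alcohol (2R).

Step 12
Reactants: 16 2β-alcohol
Product: 17 (2S,5S,9R,10S)-7-(tert-butyldimethylsilyloxy)-2α-chloro-12,12-dimethoxy-13,14,15,16-tetranorlabd-8(17)-ene (both C7 epimers)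
Conditions: PPh3, CCl4, 2,6-lutidine, MeCN, 60 °C
Reagents that add atoms: tetrachloromethane, ClC(Cl)(Cl)Cl
Why: Appel reaction: the alkoxyphosphonium ion is displaced by chloride with SN2 inversion from the open α face, giving the equatorial 2α-chloride (2S).

Step 13
Reactants: 17 silyl ether chloride
Product: 18 (2S,5S,9R,10S)-2α-chloro-12,12-dimethoxy-13,14,15,16-tetranorlabd-8(17)-en-7-ol (both C7 epimers)
Conditions: n-Bu4NF, THF, 0 °C to rt
Reagents that add atoms: none
Why: Fluoride-mediated cleavage of the secondary silyl ether; the equatorial chloride has no antiperiplanar hydrogen and should not be eliminated.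

Step 14
Reactants: 18 allylic alcohols
Product: 19 (2S,5S,9R,10S)-2α-chloro-12,12-dimethoxy-13,14,15,16-tetranorlabd-8(17)-en-7-one
Conditions: Dess–Martin periodinane, NaHCO3, CH2Cl2, 0 °C
Reagents that add atoms: none
Why: Dess–Martin oxidation converts both allylic C7 epimers into one cross-conjugated enone under buffered, non-enolizing conditions that avoid migration of the exocyclic double bond.

Step 15
Reactants: 19 enone
Product: 20 (2S,5S,7S,9R,10S)-2α-chloro-12,12-dimethoxy-13,14,15,16-tetranorlabd-8(17)-en-7β-ol
Conditions: NaBH4, CeCl3·7H2O, MeOH, −78 °C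
Reagents that add atoms: none
Why: Luche reduction (1,2-selective) with axial hydride attack from the α face of the ring B ketone gives the equatorial 7β-alcohol (7S).

Step 16
Reactants: 20 7β-alcohol
Product: 21 (2S,5S,7S,9R,10S)-2α-chloro-12,12-dimethoxy-13,14,15,16-tetranorlabd-8(17)-en-7β-yl acetate
Conditions: Ac2O, pyridine, DMAP (cat.), CH2Cl2, rt
Reagents that add atoms: acetic anhydride, CC(=O)OC(C)=O
Why: DMAP-catalysed acylation of the unhindered equatorial allylic alcohol, placed before the C12 hydroxyl exists so that no differentiation of alcohols is needed.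

Step 17
Reactants: 21 acetate acetal
Product: 22 (2S,5S,7S,9R,10S)-7β-acetoxy-2α-chloro-13,14,15,16-tetranorlabd-8(17)-en-12-al
Conditions: pyridinium p-toluenesulfonate, acetone/H2O, 40 °C
Reagents that add atoms: water, O
Why: Mild acid-catalysed acetal hydrolysis under conditions that leave the allylic acetate, the exocyclic alkene and the chloride intact.

Step 18
Reactants: 23 (R)-4-benzyl-1,3-oxazolidin-2-one; 24 3-cyanopropanoic acid
Product: 26 (4R)-4-benzyl-3-(3-cyanopropanoyl)-1,3-oxazolidin-2-one, via mixed pivalic anhydride 25 (not isolated)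
Conditions: t-BuCOCl, Et3N, THF, −20 °C; then LiCl, 23, rt
Reagents that add atoms: none
Why: N-Acylation of the oxazolidinone through the mixed pivalic anhydride, with attack at the less hindered cyanopropanoyl carbonyl.

Step 19
Reactants: 22 aldehyde; 26 cyano imide
Product: 28 (4R)-4-benzyl-3-[(2R,3S)-2-(cyanomethyl)-3-hydroxy-4-(decalinyl)butanoyl]-1,3-oxazolidin-2-one, the (12S,13R) syn-aldol adduct (decalinyl = C9 of the 7β-acetoxy-2α-chloro-8(17)-ene core), via Z-boron enolate 27 (not isolated)
Conditions: n-Bu2BOTf, i-Pr2NEt, CH2Cl2, −78 to 0 °C; then 22, −78 to 0 °C; pH 7 buffer, MeOH, 30% H2O2, 0 °C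
Reagents that add atoms: none
Why: Evans syn-aldol reaction: the Z-boron enolate reacts through a closed chair transition state on the face opposite to the benzyl group of the (R)-auxiliary, setting C12 (S) and C13 (R) under reagent control.

Step 20
Reactants: 28 aldol adduct
Product: 30 haterumaimide N, via primary amide 29 (not isolated)
Conditions: [PtH{(PMe2O)2H}(PMe2OH)] (5 mol %), EtOH/H2O (4:1), 70 °C; then Et3N (0.5 equiv), CH2Cl2, rt
Reagents that add atoms: water, O
Why: Platinum-catalysed hydration of the nitrile to the primary amide under neutral conditions (acetate and chloride untouched), followed by 5-exo-trig N-acyl transfer onto the activated imide carbonyl, closes the succinimide and expels the auxiliary without epimerizing C13.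

**Compound list**

1 | (S)-(+)-carvone | CC1=CC[C@@H](CC1=O)C(C)=C | starting material
2 | (1S,4S,6S)-1-methyl-4-(prop-1-en-2-yl)-7-oxabicyclo[4.1.0]heptan-2-one | C[C@]12O[C@H]1C[C@@H](CC2=O)C(C)=C | intermediate
3 | (3S)-5-oxo-3-(prop-1-en-2-yl)pentanoic acid | OC(=O)C[C@H](CC=O)C(C)=C | intermediate
4 | methyl (3S)-5,5-dimethoxy-3-(prop-1-en-2-yl)pentanoate | COC(=O)C[C@H](CC(OC)OC)C(C)=C | intermediate
5 | (3R)-5,5-dimethoxy-3-(prop-1-en-2-yl)pentanal | O=CC[C@H](CC(OC)OC)C(C)=C | intermediate
6 | (3R)-5,5-dimethoxy-2-methylidene-3-(prop-1-en-2-yl)pentanal | O=CC(=C)[C@H](CC(OC)OC)C(C)=C | intermediate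
7 | 2-[(3R)-5,5-dimethoxy-3-(prop-1-en-2-yl)pent-1-en-2-yl]oxirane (both oxirane epimers) | C=C(C1CO1)[C@H](CC(OC)OC)C(C)=C | intermediate
8 | 3,3-dimethylcyclobutan-1-one | CC1(C)CC(=O)C1 | starting material
9 | RAMP, (R)-1-amino-2-(methoxymethyl)pyrrolidine | COC[C@H]1CCCN1N | starting material
10 | (2R)-N-(3,3-dimethylcyclobutylidene)-2-(methoxymethyl)pyrrolidin-1-amine | CC1(C)CC(=NN2CCC[C@@H]2COC)C1 | intermediate
11 | lithium azaenolate of 10 | [Li]N(N1CCC[C@@H]1COC)C1=CC(C)(C)C1 | intermediate
12 | lithium alkoxide of the C5-alkylated RAMP hydrazone (5S, 9R, both C7 epimers) | COC[C@H]1CCCN1N=C1CC(C)(C)[C@@H]1CC([O-])C(=C)[C@H](CC(OC)OC)C(C)=C.[Li+] | intermediate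
13 | RAMP hydrazone of 14 (5S, 9R, both C7 epimers) | COC[C@H]1CCCN1N=C1CC(C)(C)[C@@H]1CC(O[Si](C)(C)C(C)(C)C)C(=C)[C@H](CC(OC)OC)C(C)=C | intermediate
14 | (2S)-2-[(4R)-2-(tert-butyldimethylsilyloxy)-6,6-dimethoxy-3-methylidene-4-(prop-1-en-2-yl)hexyl]-3,3-dimethylcyclobutan-1-one (both C2' epimers) | O=C1CC(C)(C)[C@@H]1CC(O[Si](C)(C)C(C)(C)C)C(=C)[C@H](CC(OC)OC)C(C)=C | intermediate
15 | (5S,9R,10S)-7-(tert-butyldimethylsilyloxy)-12,12-dimethoxy-13,14,15,16-tetranorlabd-8(17)-en-2-one (both C7 epimers) | C=C1C(O[Si](C)(C)C(C)(C)C)C[C@H]2C(C)(C)CC(=O)C[C@]2(C)[C@H]1CC(OC)OC | intermediate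
16 | (2R,5S,9R,10S)-7-(tert-butyldimethylsilyloxy)-12,12-dimethoxy-13,14,15,16-tetranorlabd-8(17)-en-2β-ol (both C7 epimers) | C=C1C(O[Si](C)(C)C(C)(C)C)C[C@H]2C(C)(C)C[C@@H](O)C[C@]2(C)[C@H]1CC(OC)OC | intermediate
17 | (2S,5S,9R,10S)-7-(tert-butyldimethylsilyloxy)-2α-chloro-12,12-dimethoxy-13,14,15,16-tetranorlabd-8(17)-ene (both C7 epimers) | C=C1C(O[Si](C)(C)C(C)(C)C)C[C@H]2C(C)(C)C[C@H](Cl)C[C@]2(C)[C@H]1CC(OC)OC | intermediate
18 | (2S,5S,9R,10S)-2α-chloro-12,12-dimethoxy-13,14,15,16-tetranorlabd-8(17)-en-7-ol (both C7 epimers) | C=C1C(O)C[C@H]2C(C)(C)C[C@H](Cl)C[C@]2(C)[C@H]1CC(OC)OC | intermediate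
19 | (2S,5S,9R,10S)-2α-chloro-12,12-dimethoxy-13,14,15,16-tetranorlabd-8(17)-en-7-one | C=C1C(=O)C[C@H]2C(C)(C)C[C@H](Cl)C[C@]2(C)[C@H]1CC(OC)OC | intermediate
20 | (2S,5S,7S,9R,10S)-2α-chloro-12,12-dimethoxy-13,14,15,16-tetranorlabd-8(17)-en-7β-ol | C=C1[C@@H](O)C[C@H]2C(C)(C)C[C@H](Cl)C[C@]2(C)[C@H]1CC(OC)OC | intermediate
21 | (2S,5S,7S,9R,10S)-2α-chloro-12,12-dimethoxy-13,14,15,16-tetranorlabd-8(17)-en-7β-yl acetate | C=C1[C@@H](OC(C)=O)C[C@H]2C(C)(C)C[C@H](Cl)C[C@]2(C)[C@H]1CC(OC)OC | intermediate
22 | (2S,5S,7S,9R,10S)-7β-acetoxy-2α-chloro-13,14,15,16-tetranorlabd-8(17)-en-12-al | C=C1[C@@H](OC(C)=O)C[C@H]2C(C)(C)C[C@H](Cl)C[C@]2(C)[C@H]1CC=O | intermediate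
23 | (R)-4-benzyl-1,3-oxazolidin-2-one | O=C1N[C@H](Cc2ccccc2)CO1 | starting material
24 | 3-cyanopropanoic acid | N#CCCC(=O)O | starting material
25 | 3-cyanopropanoic pivalic anhydride | N#CCCC(=O)OC(=O)C(C)(C)C | intermediate
26 | (4R)-4-benzyl-3-(3-cyanopropanoyl)-1,3-oxazolidin-2-one | N#CCCC(=O)N1[C@H](Cc2ccccc2)COC1=O | intermediate
27 | Z-dibutylboron enolate of 26 | CCCCB(CCCC)O/C(=C\CC#N)N1[C@H](Cc2ccccc2)COC1=O | intermediate
28 | (12S,13R) syn-aldol adduct, N-acyl-(R)-4-benzyloxazolidinone with 13-cyanomethyl group | C=C1[C@@H](OC(C)=O)C[C@H]2C(C)(C)C[C@H](Cl)C[C@]2(C)[C@H]1C[C@H](O)[C@@H](CC#N)C(=O)N1[C@H](Cc2ccccc2)COC1=O | intermediate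
29 | (12S,13R) primary amide of 28 (13-carbamoylmethyl) | C=C1[C@@H](OC(C)=O)C[C@H]2C(C)(C)C[C@H](Cl)C[C@]2(C)[C@H]1C[C@H](O)[C@@H](CC(N)=O)C(=O)N1[C@H](Cc2ccccc2)COC1=O | intermediate
30 | haterumaimide N | C=C1[C@@H](OC(C)=O)C[C@H]2C(C)(C)C[C@H](Cl)C[C@]2(C)[C@H]1C[C@H](O)[C@H]1CC(=O)NC1=O | target

**Step count and risks**

Total step count: 20. Longest linear sequence: 18 (steps 1–6, 8–17, 19, 20).

Steps most likely to fail:

1. Step 10. The hindered 1,1-disubstituted olefin may insert too slowly into the neopentyl-type Rh–C5 bond, so that β-hydride loss from C6 (ring opening to an unsaturated aldehyde) or decarbonylation takes over, or the trans selectivity of the ring fusion may erode. The fallback changes the mode of C–C activation from olefin-assisted to chelation-assisted. It sets out from 14, which is condensed with 2-amino-3-methylpyridine (Ti(OEt)4, toluene) to the isolated N-(3-methylpyridin-2-yl) ketimine F1. Heating F1 with [Rh(C2H4)2Cl]2 and P(3,5-(CF3)2C6H3)3 in 1,4-dioxane at 130 °C lets the pyridine nitrogen direct rhodium into the C2–C5 bond without prior olefin binding and should give the ring-expanded decalin ketimine F2. Hydrolysis of F2 on wet silica gel comes back to the route at 15. Under these conditions C5 can equilibrate through the enamine tautomer, so the matched epimer would be drained dynamically.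

2. Step 8. The hindered azaenolate may open the oxirane sluggishly, with competing attack at the allylic carbon C7 or at C17, or with poor facial selectivity at C5. The fallback replaces the oxirane by a primary iodide, the classical electrophile of this alkylation. It sets out from 7, which is opened at the terminal carbon with LiI/AcOH in THF to the iodohydrin F3 and silylated (t-BuMe2SiOTf, 2,6-lutidine) to the β-silyloxy iodide F4. Azaenolate 11 (from 10 and LiN(i-Pr)2) is then alkylated with F4 at −100 to −78 °C, and the route is rejoined at 13.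

3. Step 12. The axial alkoxyphosphonium ion has antiperiplanar axial hydrogens at C1 and C3, so E2 elimination to the ring A olefins may compete with substitution. The fallback separates activation from displacement. It sets out from 16, which is converted with chloromethanesulfonyl chloride and pyridine into the isolated 2β-chloromethanesulfonate F5. Displacement of F5 with LiCl in DMF at 40 °C, a non-basic medium with a better leaving group, should proceed with inversion and comes back to the route at 17.

**Further compounds**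

F1 | step 10 | N-(3-methylpyridin-2-yl) ketimine of 14 | Cc1cccnc1N=C1CC(C)(C)[C@@H]1CC(O[Si](C)(C)C(C)(C)C)C(=C)[C@H](CC(OC)OC)C(C)=C
F2 | step 10 | N-(3-methylpyridin-2-yl) ketimine of 15 | C=C1C(O[Si](C)(C)C(C)(C)C)C[C@H]2C(C)(C)CC(=Nc3ncccc3C)C[C@]2(C)[C@H]1CC(OC)OC
F3 | step 8 | (4R)-1-iodo-6,6-dimethoxy-3-methylidene-4-(prop-1-en-2-yl)hexan-2-ol (both C2 epimers) | C=C(C(O)CI)[C@H](CC(OC)OC)C(C)=C
F4 | step 8 | tert-butyldimethylsilyl ether of F3 | C=C(C(CI)O[Si](C)(C)C(C)(C)C)[C@H](CC(OC)OC)C(C)=C
F5 | step 12 | 2β-chloromethanesulfonate of 16 | C=C1C(O[Si](C)(C)C(C)(C)C)C[C@H]2C(C)(C)C[C@@H](OS(=O)(=O)CCl)C[C@]2(C)[C@H]1CC(OC)OC
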